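**Retrosynthetic overview**
1. Feature: the oxane ring is numbered O1, C2 (aryl), C3 (cinnamyl), C4, C5 (carbinol-bearing), C6, and is 2,3,5-all-cis. O1–C2–C3 together with the CH2 on C3 is a masked β-aryl-β-hydroxy ester. C4–C5–C6 is a three-carbon unit that can be electrophilic at both ends while C5 holds an exocyclic methylene.
2. Key disconnection: C3–C4 and O1–C6 are cut together. This gives the dianion of the (R)-hydroxy ester and 3-chloro-2-(chloromethyl)prop-1-ene. The oxane is the only ring made; the three benzene rings are bought.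
3. C2 comes from asymmetric hydrogenation of the aroylacetate built from 4'-hydroxyacetophenone and diethyl carbonate. C3 follows from C2 in the annulation.
4. The ester carbon is converted into the cinnamyl CH2 first (CH2OH, CH2I, nickel coupling with the bromostyrene from p-coumaric acid). No ester is then left to lactonise onto the cis C5 arm or to compete for the aryl metal.
5. The exocyclic methylene then becomes the carbinol carbon: 9-BBN sets C5, oxidation follows, a ligand-controlled arylzinc addition sets the carbinol, and one fluoride step frees the three phenols.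

Key step: step 4

Remark on the chemistry: the SMILES is read as the 2,3,5-all-cis oxane (2R,3S,5R) with an (R)-carbinol and an (E)-alkene; triisopropylsilyl (TIPS) protects the two phenols that must pass a lithium alkoxide and perborate, and tert-butyldimethylsilyl protects the one that enters last.

Step 1
Reactants: 1 4'-hydroxyacetophenone; 2 diethyl carbonate
Product: 3 ethyl 3-(4-hydroxyphenyl)-3-oxopropanoate
Conditions: NaH (3.5 equiv), THF, reflux; aq HCl, 0 °C
Reagents that add atoms: none
Why: Crossed Claisen condensation (carbethoxylation), in which the ketone enolate of the phenoxide is acylated on carbon by the non-enolisable carbonate, the equilibrium is pulled through by deprotonation of the β-keto ester, and any aryl carbonate formed on the phenoxide is returned by ethoxide.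

Step 2
Reactants: 3 ethyl 3-(4-hydroxyphenyl)-3-oxopropanoate
Product: 4 ethyl 3-oxo-3-[4-(triisopropylsilyloxy)phenyl]propanoate
Conditions: TIPSCl, imidazole, DMF, 0 °C to rt
Reagents that add atoms: triisopropylsilyl chloride, CC(C)[Si](Cl)(C(C)C)C(C)C
Why: Imidazole-promoted silyl ether formation is selective for the phenol, and the bulky silyl group is chosen because this aryl ether must later withstand a lithium alkoxide, an aluminium hydride and perborate.

Step 3
Reactants: 4 ethyl 3-oxo-3-[4-(triisopropylsilyloxy)phenyl]propanoate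
Product: 5 ethyl (R)-3-hydroxy-3-[4-(triisopropylsilyloxy)phenyl]propanoate
Conditions: [RuCl(p-cymene)((S)-SEGPHOS)]Cl (0.5 mol%), H2 (30 bar), EtOH, 50 °C
Reagents that add atoms: none
Why: Noyori asymmetric hydrogenation of a β-keto ester, in which the ester-chelated ketone is reduced on one face of the chiral diphosphine–ruthenium hydride; for aroylacetates the (S)-configured biaryl ligand is the one that leads to the (R)-alcohol, the future C2.

Step 4
Reactants: 5 ethyl (R)-3-hydroxy-3-[4-(triisopropylsilyloxy)phenyl]propanoate; 6 3-chloro-2-(chloromethyl)prop-1-ene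
Product: 9 ethyl (2R,3S)-5-methylidene-2-[4-(triisopropylsilyloxy)phenyl]oxane-3-carboxylate, via dilithium alkoxide-enolate 7 (not isolated), via lithium chloro alkoxide 8 (not isolated)
Conditions: LiN(i-Pr)2 (2.0 equiv), THF, −78 to −20 °C; 6 (1.5 equiv), DMPU, LiI (20 mol%), −78 to 0 °C; then rt; pH 7 buffer
Reagents that add atoms: none
Why: Proposed new method: two equivalents of LiN(i-Pr)2 convert 5 into the lithium-bridged alkoxide–enolate 7, whose enolate carbon displaces one chloride of 6 (direct and allylically transposed attack give the same product) to form C3–C4 in 8, and the remaining lithium alkoxide, loosened by DMPU and helped by iodide exchange, then displaces the second allylic chloride to form O1–C6. The closest known reactions are the Fráter–Seebach anti-alkylation of β-hydroxy ester dianions with allylic halides and the intramolecular Williamson ether synthesis; what has not been shown is their merger in one flask on an aldolate-type alkoxide and a 1,3-bis-electrophile. The oxane ring closes in the 6-exo-tet mode, with the departing chloride outside the forming ring. C3 is set by 1,2-induction from C2: in the six-membered lithium chelate the aryl group covers one enolate face, the electrophile enters from the other, and the resulting anti (2S,3R) open-chain relationship becomes the 2,3-cis relationship once the oxygen and the new CH2 are tied into the ring. The step needs C-alkylation before O-alkylation, secured by the much higher nucleophilicity of the enolate carbon over the aggregated alkoxide, and it needs closure to outrun retro-aldol cleavage, C3 epimerisation and β-elimination, secured by the allylic leaving group, by lithium as the only counter-ion and by the stoichiometry, since the second equivalent of base ends up as LiCl and none is left to enolise 9.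

Step 5
Reactants: 9 ethyl (2R,3S)-5-methylidene-2-[4-(triisopropylsilyloxy)phenyl]oxane-3-carboxylate
Product: 10 {(2R,3R)-5-methylidene-2-[4-(triisopropylsilyloxy)phenyl]oxan-3-yl}methanol
Conditions: i-Bu2AlH (2.5 equiv), CH2Cl2, −78 to 0 °C; aq potassium sodium tartrate
Reagents that add atoms: none
Why: Ester reduction with a non-basic aluminium hydride runs through the aldehyde to the primary alcohol without enolising C3 or touching the alkene and the aryl silyl ether, so both stereocentres are carried over (the C3 descriptor changes only through priorities).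

Step 6
Reactants: 10 {(2R,3R)-5-methylidene-2-[4-(triisopropylsilyloxy)phenyl]oxan-3-yl}methanol
Product: 11 (2R,3S)-3-(iodomethyl)-5-methylidene-2-[4-(triisopropylsilyloxy)phenyl]oxane
Conditions: PPh3, I2, imidazole (premixed), CH2Cl2, 0 °C; then 10, 0 °C to rt
Reagents that add atoms: iodine, [I][I]
Why: Appel reaction, in which the preformed iodophosphonium salt activates the primary hydroxyl for SN2 displacement by iodide, and premixing leaves no free iodine for iodoetherification onto the exocyclic alkene.

Step 7
Reactants: 12 p-coumaric acid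
Product: 14 (E)-3-[4-(triisopropylsilyloxy)phenyl]prop-2-enoic acid, via bis-silylated coumarate 13 (not isolated)
Conditions: TIPSCl (2.2 equiv), imidazole, DMF, rt; K2CO3, THF/MeOH/H2O, rt; aq HCl to pH 3
Reagents that add atoms: triisopropylsilyl chloride, CC(C)[Si](Cl)(C(C)C)C(C)C
Why: Exhaustive silylation followed by selective hydrolysis relies on a silyl ester being far more labile than an aryl triisopropylsilyl ether towards mild aqueous carbonate.

Step 8
Reactants: 14 (E)-3-[4-(triisopropylsilyloxy)phenyl]prop-2-enoic acid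
Product: 15 (E)-1-(2-bromoethenyl)-4-(triisopropylsilyloxy)benzene
Conditions: NBS, LiOAc (20 mol%), MeCN/H2O, rt
Reagents that add atoms: N-bromosuccinimide, O=C1CCC(=O)N1Br
Why: Catalytic Hunsdiecker-type bromodecarboxylation, in which the electron-rich cinnamate takes up electrophilic bromine next to the carboxylate and the donor-stabilised benzylic cation loses CO2 to give the more stable (E)-β-bromostyrene.

Step 9
Reactants: 11 (2R,3S)-3-(iodomethyl)-5-methylidene-2-[4-(triisopropylsilyloxy)phenyl]oxane; 15 (E)-1-(2-bromoethenyl)-4-(triisopropylsilyloxy)benzene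
Product: 16 (2R,3S)-5-methylidene-2-[4-(triisopropylsilyloxy)phenyl]-3-{(E)-3-[4-(triisopropylsilyloxy)phenyl]prop-2-enyl}oxane
Conditions: NiI2(2,2'-bipyridine) (5 mol%), Mn powder (2 equiv), NaI (25 mol%), 15 (1.3 equiv), DMPU, rt
Reagents that add atoms: none
Why: Nickel-catalysed reductive cross-electrophile coupling, in which zerovalent nickel inserts into the alkenyl bromide with retention of geometry, the primary iodide enters as a radical and reductive elimination forms the CH2–CH= bond; the radical has only 4-exo or 5-endo paths to the exocyclic alkene and no stereocentre is involved.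

Step 10
Reactants: 16 (2R,3S)-5-methylidene-2-[4-(triisopropylsilyloxy)phenyl]-3-{(E)-3-[4-(triisopropylsilyloxy)phenyl]prop-2-enyl}oxane
Product: 18 all-cis (2R,3S,5S)-5-(hydroxymethyl)-2-[4-(triisopropylsilyloxy)phenyl]-3-{(E)-3-[4-(triisopropylsilyloxy)phenyl]prop-2-enyl}oxane, via B-alkyl-9-BBN adduct 17 (not isolated)
Conditions: 9-BBN (1.2 equiv), THF, 0 °C to rt; NaBO3·4H2O, THF/H2O, rt
Reagents that add atoms: sodium perborate, [Na+].[Na+].O[B-]1(O)OO[B-](O)(O)OO1
Why: Brown hydroboration–oxidation, in which 9-BBN adds much faster to the 1,1-disubstituted exocyclic alkene than to the 1,2-disubstituted styrenyl alkene; in the favoured chair (C2 aryl equatorial, C3 chain axial, cheap because neither O1 nor sp2 C5 carries a syn-axial hydrogen) the axial chain blocks its own face, so hydrogen reaches C5 anti to both substituents, the CH2B arm is pushed cis to them, and oxidation retains this.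

Step 11
Reactants: 18 all-cis (2R,3S,5S)-5-(hydroxymethyl)-2-[4-(triisopropylsilyloxy)phenyl]-3-{(E)-3-[4-(triisopropylsilyloxy)phenyl]prop-2-enyl}oxane
Product: 19 (2R,3S,5R)-2-[4-(triisopropylsilyloxy)phenyl]-3-{(E)-3-[4-(triisopropylsilyloxy)phenyl]prop-2-enyl}oxane-5-carbaldehyde
Conditions: Dess–Martin periodinane, CH2Cl2, 0 °C to rt; used at once
Reagents that add atoms: none
Why: Dess–Martin oxidation works without amine base under weakly acidic conditions, which should keep the contra-thermodynamic C5 aldehyde from epimerising and leaves the styrene and the silyl ethers alone.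

Step 12
Reactants: 19 (2R,3S,5R)-2-[4-(triisopropylsilyloxy)phenyl]-3-{(E)-3-[4-(triisopropylsilyloxy)phenyl]prop-2-enyl}oxane-5-carbaldehyde; 20 (4-bromophenoxy)(tert-butyl)dimethylsilane
Product: 24 (R)-[4-(tert-butyldimethylsilyloxy)phenyl]{(2R,3S,5R)-2-[4-(triisopropylsilyloxy)phenyl]-3-[(E)-3-[4-(triisopropylsilyloxy)phenyl]prop-2-enyl]oxan-5-yl}methanol, via aryllithium 21 (not isolated), via arylzinc chloride 22 (not isolated), via aryl(butyl)zinc 23 (not isolated)
Conditions: 20 (2 equiv), n-BuLi, t-BuOMe, −78 °C; ZnCl2, 0 °C; n-BuLi, −78 to 0 °C; N,N,N',N'-tetraethylethylenediamine, toluene; (2S)-(−)-3-exo-morpholinoisoborneol [(−)-MIB, 10 mol%]; 19, 0 °C; aq NH4Cl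
Reagents that add atoms: none
Why: Catalytic enantioselective aryl transfer from a mixed aryl(alkyl)zinc under amino-alkoxide zinc catalysis (the arylzinc counterpart of the Noyori dialkylzinc addition), where the two ring arms on C5 (C4H2 and C6H2) differ too little and a chelate to O1 would need the C3 and C5 groups both axial, so the new centre is put under ligand control: (−)-MIB is expected to deliver the aryl group to the Si face of the formyl group and so give the (R)-carbinol, the weakly basic zinc reagent should leave C5 untouched, and the diamine ties up LiCl that would drive an unselective background addition.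

Step 13
Reactants: 24 (R)-[4-(tert-butyldimethylsilyloxy)phenyl]{(2R,3S,5R)-2-[4-(triisopropylsilyloxy)phenyl]-3-[(E)-3-[4-(triisopropylsilyloxy)phenyl]prop-2-enyl]oxan-5-yl}methanol
Product: 25 4-[(2R,3S,5R)-5-[(R)-hydroxy(4-hydroxyphenyl)methyl]-3-[(E)-3-(4-hydroxyphenyl)prop-2-enyl]oxan-2-yl]phenol (CNP0182155.1)
Conditions: Bu4NF/AcOH (1:1, 3.5 equiv), THF, 0 °C
Reagents that add atoms: none
Why: Fluoride-driven cleavage of all three aryl silyl ethers through Si–F bond formation, with acetic acid keeping the phenols protonated so that neither the C2 benzylic ether nor the benzylic carbinol can ionise through a para-quinone methide.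

**Compound list**
1 | 4'-hydroxyacetophenone | CC(=O)c1ccc(O)cc1 | starting material
2 | diethyl carbonate | CCOC(=O)OCC | starting material
3 | ethyl 3-(4-hydroxyphenyl)-3-oxopropanoate | CCOC(=O)CC(=O)c1ccc(O)cc1 | intermediate
4 | ethyl 3-oxo-3-[4-(triisopropylsilyloxy)phenyl]propanoate | CCOC(=O)CC(=O)c1ccc(O[Si](C(C)C)(C(C)C)C(C)C)cc1 | intermediate
5 | ethyl (R)-3-hydroxy-3-[4-(triisopropylsilyloxy)phenyl]propanoate | CCOC(=O)C[C@@H](O)c1ccc(O[Si](C(C)C)(C(C)C)C(C)C)cc1 | intermediate
6 | 3-chloro-2-(chloromethyl)prop-1-ene | C=C(CCl)CCl | starting material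
7 | dilithium alkoxide–enolate of 5, enolate oxygen cis to the carbinol carbon (not isolated) | [Li+].[Li+].CCO/C([O-])=C/[C@@H]([O-])c1ccc(O[Si](C(C)C)(C(C)C)C(C)C)cc1 | intermediate
8 | lithium alkoxide of ethyl (2S,3R)-2-[2-(chloromethyl)prop-2-enyl]-3-hydroxy-3-[4-(triisopropylsilyloxy)phenyl]propanoate (not isolated) | [Li+].CCOC(=O)[C@@H](CC(=C)CCl)[C@@H]([O-])c1ccc(O[Si](C(C)C)(C(C)C)C(C)C)cc1 | intermediate
9 | ethyl (2R,3S)-5-methylidene-2-[4-(triisopropylsilyloxy)phenyl]oxane-3-carboxylate (2,3-cis) | CCOC(=O)[C@H]2CC(=C)CO[C@H]2c1ccc(O[Si](C(C)C)(C(C)C)C(C)C)cc1 | intermediate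
10 | {(2R,3R)-5-methylidene-2-[4-(triisopropylsilyloxy)phenyl]oxan-3-yl}methanol | OC[C@H]2CC(=C)CO[C@H]2c1ccc(O[Si](C(C)C)(C(C)C)C(C)C)cc1 | intermediate
11 | (2R,3S)-3-(iodomethyl)-5-methylidene-2-[4-(triisopropylsilyloxy)phenyl]oxane | IC[C@H]2CC(=C)CO[C@H]2c1ccc(O[Si](C(C)C)(C(C)C)C(C)C)cc1 | intermediate
12 | p-coumaric acid | O=C(O)/C=C/c1ccc(O)cc1 | starting material
13 | triisopropylsilyl (E)-3-[4-(triisopropylsilyloxy)phenyl]prop-2-enoate (not isolated) | CC(C)[Si](C(C)C)(C(C)C)OC(=O)/C=C/c1ccc(O[Si](C(C)C)(C(C)C)C(C)C)cc1 | intermediate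
14 | (E)-3-[4-(triisopropylsilyloxy)phenyl]prop-2-enoic acid | OC(=O)/C=C/c1ccc(O[Si](C(C)C)(C(C)C)C(C)C)cc1 | intermediate
15 | (E)-1-(2-bromoethenyl)-4-(triisopropylsilyloxy)benzene | Br/C=C/c1ccc(O[Si](C(C)C)(C(C)C)C(C)C)cc1 | intermediate
16 | (2R,3S)-5-methylidene-2-[4-(triisopropylsilyloxy)phenyl]-3-{(E)-3-[4-(triisopropylsilyloxy)phenyl]prop-2-enyl}oxane | CC(C)[Si](C(C)C)(C(C)C)Oc1ccc(/C=C/C[C@H]2CC(=C)CO[C@H]2c4ccc(O[Si](C(C)C)(C(C)C)C(C)C)cc4)cc1 | intermediate
17 | B-alkyl-9-BBN adduct of 16, boron on the former methylene carbon, all-cis ring (not isolated) | CC(C)[Si](C(C)C)(C(C)C)Oc1ccc(/C=C/C[C@H]2C[C@@H](CB3C5CCCC3CCC5)CO[C@H]2c4ccc(O[Si](C(C)C)(C(C)C)C(C)C)cc4)cc1 | intermediate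
18 | all-cis (2R,3S,5S)-5-(hydroxymethyl)-2-[4-(triisopropylsilyloxy)phenyl]-3-{(E)-3-[4-(triisopropylsilyloxy)phenyl]prop-2-enyl}oxane | CC(C)[Si](C(C)C)(C(C)C)Oc1ccc(/C=C/C[C@H]2C[C@@H](CO)CO[C@H]2c4ccc(O[Si](C(C)C)(C(C)C)C(C)C)cc4)cc1 | intermediate
19 | (2R,3S,5R)-2-[4-(triisopropylsilyloxy)phenyl]-3-{(E)-3-[4-(triisopropylsilyloxy)phenyl]prop-2-enyl}oxane-5-carbaldehyde | CC(C)[Si](C(C)C)(C(C)C)Oc1ccc(/C=C/C[C@H]2C[C@@H](C=O)CO[C@H]2c4ccc(O[Si](C(C)C)(C(C)C)C(C)C)cc4)cc1 | intermediate
20 | (4-bromophenoxy)(tert-butyl)dimethylsilane | Brc1ccc(O[Si](C)(C)C(C)(C)C)cc1 | starting material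
21 | 4-(tert-butyldimethylsilyloxy)phenyllithium (not isolated) | [Li]c1ccc(O[Si](C)(C)C(C)(C)C)cc1 | intermediate
22 | 4-(tert-butyldimethylsilyloxy)phenylzinc chloride (not isolated) | Cl[Zn]c1ccc(O[Si](C)(C)C(C)(C)C)cc1 | intermediate
23 | butyl[4-(tert-butyldimethylsilyloxy)phenyl]zinc (not isolated) | CCCC[Zn]c1ccc(O[Si](C)(C)C(C)(C)C)cc1 | intermediate
24 | (R)-[4-(tert-butyldimethylsilyloxy)phenyl]{(2R,3S,5R)-2-[4-(triisopropylsilyloxy)phenyl]-3-[(E)-3-[4-(triisopropylsilyloxy)phenyl]prop-2-enyl]oxan-5-yl}methanol | CC(C)[Si](C(C)C)(C(C)C)Oc1ccc(/C=C/C[C@H]2C[C@@H]([C@@H](O)c3ccc(O[Si](C)(C)C(C)(C)C)cc3)CO[C@H]2c4ccc(O[Si](C(C)C)(C(C)C)C(C)C)cc4)cc1 | intermediate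
25 | 4-[(2R,3S,5R)-5-[(R)-hydroxy(4-hydroxyphenyl)methyl]-3-[(E)-3-(4-hydroxyphenyl)prop-2-enyl]oxan-2-yl]phenol | Oc1ccc(/C=C/C[C@H]2C[C@@H]([C@@H](O)c3ccc(O)cc3)CO[C@H]2c2ccc(O)cc2)cc1 | target

**Step count**
- Total steps: 13.
- Longest linear sequence: 11 (steps 1–6 and 9–13, from 1).

**Steps most likely to fail**

Step 4 (annulation).
- What may go wrong: retro-aldol fragmentation of the lithium aldolate while the slower O-alkylation is awaited, coupling of two dianions through one dichloride, and base-mediated epimerisation at C3 or ring-opening β-elimination of the product.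
- Fallback, from 5 and 6, back at 9: the two bond formations are separated.
  - The dianion alkylation is run as an ordinary Fráter–Seebach alkylation and quenched cold with acetic acid. This isolates ethyl (2S,3R)-2-[2-(chloromethyl)prop-2-enyl]-3-hydroxy-3-[4-(triisopropylsilyloxy)phenyl]propanoate F1.
  - Ring closure is then moved from alkoxide displacement to a Tsuji–Trost intramolecular O-allylation (Pd(PPh3)4, Et3N, THF, 50 °C).
  - Zerovalent palladium ionises the allylic chloride to a 2-substituted π-allyl complex with equivalent termini, and the neutral hydroxyl closes the six-membered ring to 9.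
  - No strong base is present, so cleavage and epimerisation lose their driving force.

Step 12 (aryl transfer).
- What may go wrong: loss of facial control through uncatalysed background addition or through coordination of zinc to O1, and slow epimerisation at C5 while the aldehyde waits for a slow catalytic turnover.
- Fallback, from 19 and 20, back at 24: bond formation and stereocontrol are separated.
  - 4-(tert-Butyldimethylsilyloxy)phenylmagnesium bromide F2 (from 20 and Mg, THF) is added quickly at −78 °C without stereocontrol. This gives the carbinol as a mixture of epimers at the new centre F3.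
  - Dess–Martin oxidation gives the aryl ketone [4-(tert-butyldimethylsilyloxy)phenyl]{(2R,3S,5R)-2-[4-(triisopropylsilyloxy)phenyl]-3-[(E)-3-[4-(triisopropylsilyloxy)phenyl]prop-2-enyl]oxan-5-yl}methanone F4.
  - Corey–Bakshi–Shibata reduction follows, with the appropriate enantiomer of 2-methyl-CBS-oxazaborolidine and catecholborane (toluene, −78 °C).
  - This reductant spares the styrene. With the aryl group as the large substituent, the catalyst enantiomer chosen should deliver hydride to the face that gives the (R)-carbinol 24.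

Step 9 (cross-electrophile coupling).
- What may go wrong: homocoupling of the alkenyl bromide, hydrodehalogenation or β-hydride loss on the alkyl side, and erosion of the alkene geometry.
- Fallback, from 11, back at 16: the C=C bond is built instead of the CH2–CH= bond.
  - Iodine–lithium exchange (t-BuLi, 2 equiv, Et2O/pentane, −78 °C) gives {(2R,3S)-5-methylidene-2-[4-(triisopropylsilyloxy)phenyl]oxan-3-yl}methyllithium F5.
  - Trapping with DMF gives 2-{(2R,3R)-5-methylidene-2-[4-(triisopropylsilyloxy)phenyl]oxan-3-yl}acetaldehyde F6, which has no stereocentre next to the formyl group.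
  - Horner–Wadsworth–Emmons olefination uses the sodium anion (NaN(SiMe3)2, THF, −78 to 0 °C) of diethyl {[4-(triisopropylsilyloxy)phenyl]methyl}phosphonate F7. F7 is made from commercial diethyl (4-hydroxybenzyl)phosphonate with TIPSCl and imidazole.
  - The olefination should give the (E)-styrene 16.

**Further compounds**
F1 | step 4 | ethyl (2S,3R)-2-[2-(chloromethyl)prop-2-enyl]-3-hydroxy-3-[4-(triisopropylsilyloxy)phenyl]propanoate | CCOC(=O)[C@@H](CC(=C)CCl)[C@@H](O)c1ccc(O[Si](C(C)C)(C(C)C)C(C)C)cc1
F2 | step 12 | 4-(tert-butyldimethylsilyloxy)phenylmagnesium bromide | Br[Mg]c1ccc(O[Si](C)(C)C(C)(C)C)cc1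
F3 | step 12 | carbinol 24 as a mixture of epimers at the carbinol carbon | CC(C)[Si](C(C)C)(C(C)C)Oc1ccc(/C=C/C[C@H]2C[C@@H](C(O)c3ccc(O[Si](C)(C)C(C)(C)C)cc3)CO[C@H]2c4ccc(O[Si](C(C)C)(C(C)C)C(C)C)cc4)cc1
F4 | step 12 | [4-(tert-butyldimethylsilyloxy)phenyl]{(2R,3S,5R)-2-[4-(triisopropylsilyloxy)phenyl]-3-[(E)-3-[4-(triisopropylsilyloxy)phenyl]prop-2-enyl]oxan-5-yl}methanone | CC(C)[Si](C(C)C)(C(C)C)Oc1ccc(/C=C/C[C@H]2C[C@@H](C(=O)c3ccc(O[Si](C)(C)C(C)(C)C)cc3)CO[C@H]2c4ccc(O[Si](C(C)C)(C(C)C)C(C)C)cc4)cc1
F5 | step 9 | {(2R,3S)-5-methylidene-2-[4-(triisopropylsilyloxy)phenyl]oxan-3-yl}methyllithium | [Li]C[C@H]2CC(=C)CO[C@H]2c1ccc(O[Si](C(C)C)(C(C)C)C(C)C)cc1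
F6 | step 9 | 2-{(2R,3R)-5-methylidene-2-[4-(triisopropylsilyloxy)phenyl]oxan-3-yl}acetaldehyde | O=CC[C@H]2CC(=C)CO[C@H]2c1ccc(O[Si](C(C)C)(C(C)C)C(C)C)cc1
F7 | step 9 | diethyl {[4-(triisopropylsilyloxy)phenyl]methyl}phosphonate | CCOP(=O)(Cc1ccc(O[Si](C(C)C)(C(C)C)C(C)C)cc1)OCC
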